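**Retrosynthetic overview**
1. Target 45 ← desilylation ← oxidation at C8 ← Suzuki–Miyaura coupling at C11–C12 of alkenyl iodide 27 (C1–C11) with alkenylboronate 42 (C12–C19 plus lactone).
2. 42 ← Takai–Utimoto boryl-olefination (C12=C13) ← Heck coupling at C17–C18 of Z-alkenyl iodide 39 with vinyl lactone 32; 39 ← Stork–Zhao-type olefination of the lactol from chiral-pool lactone 33.
3. The lactone is the only ring and is formed early: Brown anti-crotylation of acrolein, acryloylation, ring-closing metathesis → 32.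
4. 27 ← Evans syn-aldol at C8–C9 (sets C9) of aldehyde 13 with iodopentenoyl imide 21, then LiBH4 removal of the auxiliary, silylation, saponification.
5. 13 ← Brown anti-crotylation (C6, C7) of aldehyde 9 ← syn-carbocupration of methyl but-2-ynoate (C3–C4) by the reagent from chiral-pool bromide 1 (C5).

Assumption: (R)-3-methyldihydrofuran-2(3H)-one 33 is bought as the single enantiomer, and "(−)-Ipc2BOMe" means the reagent made from (+)-α-pinene.

The target SMILES encodes 5R,6R,7R,9S,15R and a trans (2R,3S) lactone, and the route is built for exactly these centers.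

**Route**

Step 1
Reactants: 1 (S)-3-bromo-2-methylpropan-1-ol
Product: 2 (S)-(3-bromo-2-methylpropoxy)triethylsilane
Conditions: Et3SiCl, imidazole, CH2Cl2, 0 °C to rt
Reagents that add atoms: chlorotriethylsilane, CC[Si](Cl)(CC)CC
Why: Imidazole-promoted silylation masks the primary alcohol for the organomagnesium step as a TES ether that can later be oxidised directly; the chiral-pool center (future C5) is untouched.

Step 2
Reactants: 2 (S)-(3-bromo-2-methylpropoxy)triethylsilane; 3 methyl but-2-ynoate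
Product: 7 methyl (R,E)-3,5-dimethyl-6-(triethylsilyloxy)hex-2-enoate, via alkylmagnesium bromide 4 (not isolated), via alkylcopper 5 (not isolated), via alkenylcopper 6 (not isolated)
Conditions: Mg, THF, 40 °C; CuBr·SMe2, THF, −78 °C; 3, −78 °C; MeOH, −78 °C, then aq. NH4Cl
Reagents that add atoms: none
Why: Magnesium insertion and transmetalation give an alkylcopper that adds syn across the ynoate (carbocupration), and cold protonation of 6 with retention gives the 2E-enoate with the C3–C4 bond in place.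

Step 3
Reactants: 7 methyl (R,E)-3,5-dimethyl-6-(triethylsilyloxy)hex-2-enoate
Product: 9 methyl (R,E)-3,5-dimethyl-6-oxohex-2-enoate, via alkoxysulfonium chloride 8 (not isolated)
Conditions: (COCl)2, DMSO, CH2Cl2, −78 to −40 °C; Et3N, −78 to 0 °C
Reagents that add atoms: none
Why: Under Swern conditions activated DMSO displaces the silyl group of a primary TES ether to give alkoxysulfonium 8, which collapses with Et3N to the aldehyde in one operation; the cold work-up keeps the α-center intact.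

Step 4
Reactants: 9 methyl (R,E)-3,5-dimethyl-6-oxohex-2-enoate
Product: 11 methyl (2E,5R,6R,7S)-6-hydroxy-3,5,7-trimethylnona-2,8-dienoate, via diisopinocampheylborinate 10 (not isolated)
Conditions: trans-2-butene, KOtBu, n-BuLi, THF, −78 to −45 °C; (−)-Ipc2BOMe, −78 °C; BF3·OEt2, −78 °C; 9, −78 °C; NaBO3·4H2O, THF/H2O, rt
Reagents that add atoms: trans-2-butene, C/C=C/C
Why: In this Brown crotylboration the (E)-crotylborane reacts through a chair transition state (6,7-anti) and the Ipc ligands from (+)-α-pinene direct attack to the Si face of the aldehyde, overriding its weak Felkin bias to give the 5,6-anti (6R,7S) adduct.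

Step 5
Reactants: 11 methyl (2E,5R,6R,7S)-6-hydroxy-3,5,7-trimethylnona-2,8-dienoate
Product: 12 methyl (2E,5R,6R,7S)-6-(tert-butyldimethylsilyloxy)-3,5,7-trimethylnona-2,8-dienoate
Conditions: TBSOTf, 2,6-lutidine, CH2Cl2, −78 to 0 °C
Reagents that add atoms: tert-butyldimethylsilyl triflate, CC(C)(C)[Si](C)(C)OS(=O)(=O)C(F)(F)F
Why: The silyl triflate silylates the hindered secondary alcohol, protecting O6 through the aldol, reduction and coupling steps.

Step 6
Reactants: 12 methyl (2E,5R,6R,7S)-6-(tert-butyldimethylsilyloxy)-3,5,7-trimethylnona-2,8-dienoate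
Product: 13 methyl (2E,5R,6R,7R)-6-(tert-butyldimethylsilyloxy)-3,5,7-trimethyl-8-oxooct-2-enoate
Conditions: OsO4 (cat.), NaIO4, 2,6-lutidine, dioxane/H2O 3:1, rt
Reagents that add atoms: osmium tetroxide, O=[Os](=O)(=O)=O; sodium periodate, [Na+].[O-]I(=O)(=O)=O
Why: In this Lemieux–Johnson cleavage the monosubstituted alkene is dihydroxylated and cleaved much faster than the electron-poor trisubstituted enoate, and 2,6-lutidine suppresses epimerisation of the new α-chiral aldehyde (C8).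

Step 7
Reactants: 14 pent-3-yn-1-ol
Product: 16 (E)-4-iodopent-3-en-1-ol, via alkenylzirconocene chloride 15 (not isolated)
Conditions: Cp2Zr(H)Cl (2.5 equiv), THF, rt; I2, 0 °C
Reagents that add atoms: iodine, II
Why: Hydrozirconation is a syn addition that, after equilibration, places zirconium on the less hindered methyl-bearing alkyne carbon, and iodinolysis with retention gives the E-alkenyl iodide.

Step 8
Reactants: 16 (E)-4-iodopent-3-en-1-ol
Product: 18 (E)-4-iodopent-3-enoic acid, via aldehyde 17 (not isolated)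
Conditions: TEMPO (cat.), PhI(OAc)2, MeCN/H2O 1:1, rt
Reagents that add atoms: water, O
Why: The oxoammonium oxidation takes the primary alcohol through aldehyde 17 (as its hydrate) to the acid under non-basic conditions that leave the β,γ-double bond in place.

Step 9
Reactants: 18 (E)-4-iodopent-3-enoic acid; 19 (R)-4-benzyloxazolidin-2-one
Product: 21 (R)-4-benzyl-3-[(E)-4-iodopent-3-enoyl]oxazolidin-2-one, via mixed pivalic anhydride 20 (not isolated)
Conditions: PivCl, Et3N, THF, −20 °C; LiCl, 19, −20 °C to rt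
Reagents that add atoms: none
Why: N-acylation through the mixed anhydride (LiCl-assisted) works under mild base, so the double bond stays out of conjugation.

Step 10
Reactants: 21 (R)-4-benzyl-3-[(E)-4-iodopent-3-enoyl]oxazolidin-2-one; 13 methyl (2E,5R,6R,7R)-6-(tert-butyldimethylsilyloxy)-3,5,7-trimethyl-8-oxooct-2-enoate
Product: 24 methyl (2E,5R,6R,7S,8S,9R,10E)-9-[(R)-4-benzyl-2-oxooxazolidine-3-carbonyl]-6-(tert-butyldimethylsilyloxy)-8-hydroxy-11-iodo-3,5,7-trimethyldodeca-2,10-dienoate, via boron dienolate 22 (not isolated), via boron aldolate 23 (not isolated)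
Conditions: Bu2BOTf, Et3N, CH2Cl2, −78 to 0 °C; 13, −78 to 0 °C; pH 7 buffer, MeOH, H2O2, 0 °C
Reagents that add atoms: none
Why: In this Evans syn-aldol the Z-boron dienolate reacts at its α-carbon through a chair transition state on the face opposite the benzyl group, so the (R)-auxiliary sets C9 (9S in the target); the C8 carbinol configuration is irrelevant because it is oxidised later.

Step 11
Reactants: 24 methyl (2E,5R,6R,7S,8S,9R,10E)-9-[(R)-4-benzyl-2-oxooxazolidine-3-carbonyl]-6-(tert-butyldimethylsilyloxy)-8-hydroxy-11-iodo-3,5,7-trimethyldodeca-2,10-dienoate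
Product: 25 methyl (2E,5R,6R,7S,8R,9S,10E)-6-(tert-butyldimethylsilyloxy)-8-hydroxy-9-(hydroxymethyl)-11-iodo-3,5,7-trimethyldodeca-2,10-dienoate
Conditions: LiBH4, MeOH (1 equiv), THF, 0 °C
Reagents that add atoms: none
Why: LiBH4 reductively cleaves the activated imide carbonyl to the C9 hydroxymethyl group much faster than it attacks the conjugated methyl ester, and releases the auxiliary.

Step 12
Reactants: 25 methyl (2E,5R,6R,7S,8R,9S,10E)-6-(tert-butyldimethylsilyloxy)-8-hydroxy-9-(hydroxymethyl)-11-iodo-3,5,7-trimethyldodeca-2,10-dienoate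
Product: 26 methyl (2E,5R,6R,7S,8R,9S,10E)-6-(tert-butyldimethylsilyloxy)-9-[(tert-butyldimethylsilyloxy)methyl]-8-hydroxy-11-iodo-3,5,7-trimethyldodeca-2,10-dienoate
Conditions: TBSCl, imidazole, CH2Cl2, 0 °C
Reagents that add atoms: tert-butyldimethylsilyl chloride, CC(C)(C)[Si](C)(C)Cl
Why: Steric differentiation lets TBSCl silylate the primary hydroxyl and leave the hindered C8 secondary alcohol free for the later oxidation.

Step 13
Reactants: 26 methyl (2E,5R,6R,7S,8R,9S,10E)-6-(tert-butyldimethylsilyloxy)-9-[(tert-butyldimethylsilyloxy)methyl]-8-hydroxy-11-iodo-3,5,7-trimethyldodeca-2,10-dienoate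
Product: 27 (2E,5R,6R,7S,8R,9S,10E)-6-(tert-butyldimethylsilyloxy)-9-[(tert-butyldimethylsilyloxy)methyl]-8-hydroxy-11-iodo-3,5,7-trimethyldodeca-2,10-dienoic acid
Conditions: LiOH, THF/MeOH/H2O 3:1:1, rt to 40 °C; then 0.5 M HCl to pH 4, 0 °C
Reagents that add atoms: lithium hydroxide, [Li+].[OH-]
Why: Saponification at this stage, before any lactone or ketone is present, frees the C1 acid; TBS ethers and the alkenyl iodide tolerate hydroxide.

Step 14
Reactants: 28 acrolein
Product: 30 (3R,4S)-4-methylhexa-1,5-dien-3-ol, via diisopinocampheylborinate 29 (not isolated)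
Conditions: trans-2-butene, KOtBu, n-BuLi, THF, −78 to −45 °C; (−)-Ipc2BOMe, −78 °C; BF3·OEt2, −78 °C; 28, −78 °C; NaBO3·4H2O, THF/H2O, rt
Reagents that add atoms: trans-2-butene, C/C=C/C
Why: In this Brown crotylboration the E-crotyl geometry gives the anti relationship and the Ipc ligands from (+)-α-pinene direct Si-face attack, giving the (3R,4S)-dienol that carries both lactone stereocenters.

Step 15
Reactants: 30 (3R,4S)-4-methylhexa-1,5-dien-3-ol
Product: 31 (3R,4S)-4-methylhexa-1,5-dien-3-yl acrylate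
Conditions: acryloyl chloride, Et3N, DMAP (cat.), CH2Cl2, 0 °C
Reagents that add atoms: acryloyl chloride, C=CC(=O)Cl
Why: O-acylation of the secondary alcohol installs the second alkene for ring closure without touching a stereocenter.

Step 16
Reactants: 31 (3R,4S)-4-methylhexa-1,5-dien-3-yl acrylate
Product: 32 (5S,6R)-5-methyl-6-vinyl-5,6-dihydro-2H-pyran-2-one
Conditions: second-generation Grubbs catalyst (H2IMes)(PCy3)Cl2Ru=CHPh (5 mol %), CH2Cl2 (5 mM), 40 °C
Reagents that add atoms: none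
Why: Ring-closing metathesis between the acrylate and the homoallylic vinyl group forms the six-membered unsaturated lactone (favoured over the strained butenolide), so the anti dienol becomes the trans-5,6-disubstituted ring and the C6 vinyl group is kept for the Heck step.

Step 17
Reactants: 33 (R)-3-methyldihydrofuran-2(3H)-one
Product: 34 (3R)-3-methyltetrahydrofuran-2-ol (anomer mixture)
Conditions: i-Bu2AlH, CH2Cl2, −78 °C; aq. KNaC4H4O6
Reagents that add atoms: none
Why: Half-reduction of the lactone stops at the aluminium-bound lactol at −78 °C, giving a masked 4-hydroxy-2-methylbutanal without epimerising the α-center (future C15).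

Step 18
Reactants: 34 (3R)-3-methyltetrahydrofuran-2-ol; 35 propyltriphenylphosphonium bromide
Product: 39 (3R,4Z)-5-iodo-3-methylhept-4-en-1-ol, via ylide 36 (not isolated), via iodophosphonium iodide 37 (not isolated), via iodo ylide 38 (not isolated)
Conditions: 35, n-BuLi, THF, rt; I2, −78 °C; NaN(SiMe3)2, −20 °C; sodium salt of 34 (NaN(SiMe3)2, THF), −78 to −20 °C
Reagents that add atoms: iodine, II
Why: In this Stork–Zhao-type Wittig olefination the α-iodo ylide 38 traps the open hydroxy-aldehyde form of the lactol under kinetic control to give the Z-alkenyl iodide (iodine cis to C15) at low temperature, which preserves the α-center.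

Step 19
Reactants: 39 (3R,4Z)-5-iodo-3-methylhept-4-en-1-ol; 32 (5S,6R)-5-methyl-6-vinyl-5,6-dihydro-2H-pyran-2-one
Product: 40 (5S,6R)-6-[(1E,3Z,5R)-3-ethyl-7-hydroxy-5-methylhepta-1,3-dienyl]-5-methyl-5,6-dihydro-2H-pyran-2-one
Conditions: Pd(OAc)2 (10 mol %), Bu4NCl, NaHCO3, DMF, 40 °C
Reagents that add atoms: none
Why: In this Heck reaction the alkenyl–Pd–I species from oxidative addition adds to the CH2 terminus of the vinyl group and syn-β-hydride elimination gives the 18E-alkene with retention of the 16Z geometry, forming C17–C18 without touching a stereocenter.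

Step 20
Reactants: 40 (5S,6R)-6-[(1E,3Z,5R)-3-ethyl-7-hydroxy-5-methylhepta-1,3-dienyl]-5-methyl-5,6-dihydro-2H-pyran-2-one
Product: 41 (3R,4Z,6E)-5-ethyl-3-methyl-7-[(2R,3S)-3-methyl-6-oxo-3,6-dihydro-2H-pyran-2-yl]hepta-4,6-dienal
Conditions: Dess–Martin periodinane, NaHCO3, CH2Cl2, 0 °C to rt
Reagents that add atoms: none
Why: Buffered Dess–Martin oxidation of the primary alcohol gives the aldehyde without isomerising the triene or the lactone.

Step 21
Reactants: 41 (3R,4Z,6E)-5-ethyl-3-methyl-7-[(2R,3S)-3-methyl-6-oxo-3,6-dihydro-2H-pyran-2-yl]hepta-4,6-dienal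
Product: 42 (5S,6R)-6-[(1E,3Z,5R,7E)-3-ethyl-5-methyl-8-(4,4,5,5-tetramethyl-1,3,2-dioxaborolan-2-yl)octa-1,3,7-trienyl]-5-methyl-5,6-dihydro-2H-pyran-2-one
Conditions: CrCl2 (8 equiv), LiI, Cl2CHBpin, THF, rt
Reagents that add atoms: 2-(dichloromethyl)-4,4,5,5-tetramethyl-1,3,2-dioxaborolane, ClC(Cl)B1OC(C)(C)C(C)(C)O1
Why: In this Takai–Utimoto boryl-olefination the geminal dichromium species from the dihalomethylboronate adds to the aldehyde and eliminates to the E-alkenylboronate (C12=C13) under conditions that leave lactone and triene alone.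

Step 22
Reactants: 42 (5S,6R)-6-[(1E,3Z,5R,7E)-3-ethyl-5-methyl-8-(4,4,5,5-tetramethyl-1,3,2-dioxaborolan-2-yl)octa-1,3,7-trienyl]-5-methyl-5,6-dihydro-2H-pyran-2-one; 27 (2E,5R,6R,7S,8R,9S,10E)-6-(tert-butyldimethylsilyloxy)-9-[(tert-butyldimethylsilyloxy)methyl]-8-hydroxy-11-iodo-3,5,7-trimethyldodeca-2,10-dienoic acid
Product: 43 (2E,5R,6R,7S,8R,9S,10E,12E,15R,16Z,18E)-6-(tert-butyldimethylsilyloxy)-9-[(tert-butyldimethylsilyloxy)methyl]-17-ethyl-8-hydroxy-3,5,7,11,15-pentamethyl-19-[(2R,3S)-3-methyl-6-oxo-3,6-dihydro-2H-pyran-2-yl]nonadeca-2,10,12,16,18-pentaenoic acid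
Conditions: Pd(PPh3)4 (10 mol %), TlOEt, THF/H2O 3:1, rt, degassed
Reagents that add atoms: none
Why: In this Suzuki–Miyaura coupling oxidative addition into the alkenyl iodide, TlOEt-accelerated transmetalation of the alkenylboronate and reductive elimination join C11–C12 at room temperature with retention of both alkene geometries.

Step 23
Reactants: 43 (2E,5R,6R,7S,8R,9S,10E,12E,15R,16Z,18E)-6-(tert-butyldimethylsilyloxy)-9-[(tert-butyldimethylsilyloxy)methyl]-17-ethyl-8-hydroxy-3,5,7,11,15-pentamethyl-19-[(2R,3S)-3-methyl-6-oxo-3,6-dihydro-2H-pyran-2-yl]nonadeca-2,10,12,16,18-pentaenoic acid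
Product: 44 (2E,5R,6R,7R,9S,10E,12E,15R,16Z,18E)-6-(tert-butyldimethylsilyloxy)-9-[(tert-butyldimethylsilyloxy)methyl]-17-ethyl-3,5,7,11,15-pentamethyl-19-[(2R,3S)-3-methyl-6-oxo-3,6-dihydro-2H-pyran-2-yl]-8-oxononadeca-2,10,12,16,18-pentaenoic acid
Conditions: Dess–Martin periodinane, NaHCO3, CH2Cl2, 0 °C
Reagents that add atoms: none
Why: Buffered Dess–Martin oxidation converts the only free hydroxyl (C8) into the ketone after all basic steps are over, so the now enolisable C9 and C7 centers are never exposed to base.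

Step 24
Reactants: 44 (2E,5R,6R,7R,9S,10E,12E,15R,16Z,18E)-6-(tert-butyldimethylsilyloxy)-9-[(tert-butyldimethylsilyloxy)methyl]-17-ethyl-3,5,7,11,15-pentamethyl-19-[(2R,3S)-3-methyl-6-oxo-3,6-dihydro-2H-pyran-2-yl]-8-oxononadeca-2,10,12,16,18-pentaenoic acid
Product: 45 (2E,5R,6R,7R,9S,10E,12E,15R,16Z,18E)-17-ethyl-6-hydroxy-9-(hydroxymethyl)-3,5,7,11,15-pentamethyl-19-[(2R,3S)-3-methyl-6-oxo-3,6-dihydro-2H-pyran-2-yl]-8-oxononadeca-2,10,12,16,18-pentaenoic acid
Conditions: HF·pyridine, pyridine, THF, 0 °C to rt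
Reagents that add atoms: none
Why: Pyridine-buffered fluoride desilylation removes both TBS ethers under conditions mild enough for the β-hydroxy ketone, polyene and lactone, giving the target without epimerisation at C9.

**Compound list**
1 | (S)-3-bromo-2-methylpropan-1-ol | OC[C@H](C)CBr | starting material
2 | (S)-(3-bromo-2-methylpropoxy)triethylsilane | CC[Si](CC)(CC)OC[C@H](C)CBr | intermediate
3 | methyl but-2-ynoate | CC#CC(=O)OC | starting material
4 | [(S)-2-methyl-3-(triethylsilyloxy)propyl]magnesium bromide (not isolated) | CC[Si](CC)(CC)OC[C@H](C)C[Mg]Br | intermediate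
5 | [(S)-2-methyl-3-(triethylsilyloxy)propyl]copper (not isolated) | CC[Si](CC)(CC)OC[C@H](C)C[Cu] | intermediate
6 | methyl (R,Z)-2-cuprio-3,5-dimethyl-6-(triethylsilyloxy)hex-2-enoate, syn adduct (not isolated) | COC(=O)/C([Cu])=C(C)/C[C@@H](C)CO[Si](CC)(CC)CC | intermediate
7 | methyl (R,E)-3,5-dimethyl-6-(triethylsilyloxy)hex-2-enoate | COC(=O)/C=C(C)/C[C@@H](C)CO[Si](CC)(CC)CC | intermediate
8 | alkoxydimethylsulfonium chloride of methyl (R,E)-6-hydroxy-3,5-dimethylhex-2-enoate (not isolated) | COC(=O)/C=C(C)/C[C@@H](C)CO[S+](C)C.[Cl-] | intermediate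
9 | methyl (R,E)-3,5-dimethyl-6-oxohex-2-enoate | COC(=O)/C=C(C)/C[C@@H](C)C=O | intermediate
10 | O-diisopinocampheylboryl ether of 11 (not isolated) | COC(=O)/C=C(C)/C[C@@H](C)[C@@H](OB([C@@H]1C[C@@H]2C[C@H]([C@H]1C)C2(C)C)[C@@H]1C[C@@H]2C[C@H]([C@H]1C)C2(C)C)[C@@H](C)C=C | intermediate
11 | methyl (2E,5R,6R,7S)-6-hydroxy-3,5,7-trimethylnona-2,8-dienoate | COC(=O)/C=C(C)/C[C@@H](C)[C@@H](O)[C@@H](C)C=C | intermediate
12 | methyl (2E,5R,6R,7S)-6-(tert-butyldimethylsilyloxy)-3,5,7-trimethylnona-2,8-dienoate | COC(=O)/C=C(C)/C[C@@H](C)[C@@H](O[Si](C)(C)C(C)(C)C)[C@@H](C)C=C | intermediate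
13 | methyl (2E,5R,6R,7R)-6-(tert-butyldimethylsilyloxy)-3,5,7-trimethyl-8-oxooct-2-enoate | COC(=O)/C=C(C)/C[C@@H](C)[C@@H](O[Si](C)(C)C(C)(C)C)[C@@H](C)C=O | intermediate
14 | pent-3-yn-1-ol | CC#CCCO | starting material
15 | (E)-alkenylzirconocene chloride from 14, Zr on C4, oxygen bound to a second Cp2ZrCl (not isolated) | C/C(=C\CCO[Zr](Cl)(C1C=CC=C1)C1C=CC=C1)[Zr](Cl)(C1C=CC=C1)C1C=CC=C1 | intermediate
16 | (E)-4-iodopent-3-en-1-ol | OCC/C=C(C)/I | intermediate
17 | (E)-4-iodopent-3-enal (not isolated) | O=CC/C=C(C)/I | intermediate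
18 | (E)-4-iodopent-3-enoic acid | OC(=O)C/C=C(C)/I | intermediate
19 | (R)-4-benzyloxazolidin-2-one | O=C1OC[C@@H](Cc2ccccc2)N1 | starting material
20 | (E)-4-iodopent-3-enoic pivalic anhydride (not isolated) | CC(C)(C)C(=O)OC(=O)C/C=C(C)/I | intermediate
21 | (R)-4-benzyl-3-[(E)-4-iodopent-3-enoyl]oxazolidin-2-one | O=C1OC[C@@H](Cc2ccccc2)N1C(=O)C/C=C(C)/I | intermediate
22 | dibutylboron (Z)-dienolate of 21 (not isolated) | CCCCB(CCCC)O/C(=C\C=C(C)\I)N1[C@H](Cc2ccccc2)COC1=O | intermediate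
23 | O-dibutylboryl aldolate of 24 (not isolated) | COC(=O)/C=C(C)/C[C@@H](C)[C@@H](O[Si](C)(C)C(C)(C)C)[C@@H](C)[C@H](OB(CCCC)CCCC)[C@@H](/C=C(C)/I)C(=O)N1[C@H](Cc2ccccc2)COC1=O | intermediate
24 | methyl (2E,5R,6R,7S,8S,9R,10E)-9-[(R)-4-benzyl-2-oxooxazolidine-3-carbonyl]-6-(tert-butyldimethylsilyloxy)-8-hydroxy-11-iodo-3,5,7-trimethyldodeca-2,10-dienoate | COC(=O)/C=C(C)/C[C@@H](C)[C@@H](O[Si](C)(C)C(C)(C)C)[C@@H](C)[C@H](O)[C@@H](/C=C(C)/I)C(=O)N1[C@H](Cc2ccccc2)COC1=O | intermediate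
25 | methyl (2E,5R,6R,7S,8R,9S,10E)-6-(tert-butyldimethylsilyloxy)-8-hydroxy-9-(hydroxymethyl)-11-iodo-3,5,7-trimethyldodeca-2,10-dienoate | COC(=O)/C=C(C)/C[C@@H](C)[C@@H](O[Si](C)(C)C(C)(C)C)[C@@H](C)[C@H](O)[C@@H](/C=C(C)/I)CO | intermediate
26 | methyl (2E,5R,6R,7S,8R,9S,10E)-6-(tert-butyldimethylsilyloxy)-9-[(tert-butyldimethylsilyloxy)methyl]-8-hydroxy-11-iodo-3,5,7-trimethyldodeca-2,10-dienoate | COC(=O)/C=C(C)/C[C@@H](C)[C@@H](O[Si](C)(C)C(C)(C)C)[C@@H](C)[C@H](O)[C@@H](/C=C(C)/I)CO[Si](C)(C)C(C)(C)C | intermediate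
27 | (2E,5R,6R,7S,8R,9S,10E)-6-(tert-butyldimethylsilyloxy)-9-[(tert-butyldimethylsilyloxy)methyl]-8-hydroxy-11-iodo-3,5,7-trimethyldodeca-2,10-dienoic acid | OC(=O)/C=C(C)/C[C@@H](C)[C@@H](O[Si](C)(C)C(C)(C)C)[C@@H](C)[C@H](O)[C@@H](/C=C(C)/I)CO[Si](C)(C)C(C)(C)C | intermediate
28 | acrolein | C=CC=O | starting material
29 | O-diisopinocampheylboryl ether of 30 (not isolated) | C=C[C@@H](OB([C@@H]1C[C@@H]2C[C@H]([C@H]1C)C2(C)C)[C@@H]1C[C@@H]2C[C@H]([C@H]1C)C2(C)C)[C@@H](C)C=C | intermediate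
30 | (3R,4S)-4-methylhexa-1,5-dien-3-ol | C=C[C@@H](O)[C@@H](C)C=C | intermediate
31 | (3R,4S)-4-methylhexa-1,5-dien-3-yl acrylate | C=CC(=O)O[C@H](C=C)[C@@H](C)C=C | intermediate
32 | (5S,6R)-5-methyl-6-vinyl-5,6-dihydro-2H-pyran-2-one | C=C[C@H]1OC(=O)C=C[C@@H]1C | intermediate
33 | (R)-3-methyldihydrofuran-2(3H)-one | C[C@@H]1CCOC1=O | starting material
34 | (3R)-3-methyltetrahydrofuran-2-ol (anomer mixture) | C[C@@H]1CCOC1O | intermediate
35 | propyltriphenylphosphonium bromide | CCC[P+](c1ccccc1)(c1ccccc1)c1ccccc1.[Br-] | starting material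
36 | propylidenetriphenylphosphorane (not isolated) | CCC=P(c1ccccc1)(c1ccccc1)c1ccccc1 | intermediate
37 | (1-iodopropyl)triphenylphosphonium iodide (not isolated) | CCC(I)[P+](c1ccccc1)(c1ccccc1)c1ccccc1.[I-] | intermediate
38 | (1-iodopropylidene)triphenylphosphorane (not isolated) | CCC(I)=P(c1ccccc1)(c1ccccc1)c1ccccc1 | intermediate
39 | (3R,4Z)-5-iodo-3-methylhept-4-en-1-ol | OCC[C@@H](C)/C=C(\I)CC | intermediate
40 | (5S,6R)-6-[(1E,3Z,5R)-3-ethyl-7-hydroxy-5-methylhepta-1,3-dienyl]-5-methyl-5,6-dihydro-2H-pyran-2-one | OCC[C@@H](C)/C=C(CC)\C=C\[C@H]1OC(=O)C=C[C@@H]1C | intermediate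
41 | (3R,4Z,6E)-5-ethyl-3-methyl-7-[(2R,3S)-3-methyl-6-oxo-3,6-dihydro-2H-pyran-2-yl]hepta-4,6-dienal | O=CC[C@@H](C)/C=C(CC)\C=C\[C@H]1OC(=O)C=C[C@@H]1C | intermediate
42 | (5S,6R)-6-[(1E,3Z,5R,7E)-3-ethyl-5-methyl-8-(4,4,5,5-tetramethyl-1,3,2-dioxaborolan-2-yl)octa-1,3,7-trienyl]-5-methyl-5,6-dihydro-2H-pyran-2-one | CC1(C)OB(/C=C/C[C@@H](C)/C=C(CC)\C=C\[C@H]2OC(=O)C=C[C@@H]2C)OC1(C)C | intermediate
43 | (2E,5R,6R,7S,8R,9S,10E,12E,15R,16Z,18E)-6-(tert-butyldimethylsilyloxy)-9-[(tert-butyldimethylsilyloxy)methyl]-17-ethyl-8-hydroxy-3,5,7,11,15-pentamethyl-19-[(2R,3S)-3-methyl-6-oxo-3,6-dihydro-2H-pyran-2-yl]nonadeca-2,10,12,16,18-pentaenoic acid | CCC(=C/[C@H](C)C/C=C/C(C)=C/[C@@H](CO[Si](C)(C)C(C)(C)C)[C@@H](O)[C@H](C)[C@H](O[Si](C)(C)C(C)(C)C)[C@H](C)C/C(C)=C/C(=O)O)/C=C/[C@H]1OC(=O)C=C[C@@H]1C | intermediate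
44 | (2E,5R,6R,7R,9S,10E,12E,15R,16Z,18E)-6-(tert-butyldimethylsilyloxy)-9-[(tert-butyldimethylsilyloxy)methyl]-17-ethyl-3,5,7,11,15-pentamethyl-19-[(2R,3S)-3-methyl-6-oxo-3,6-dihydro-2H-pyran-2-yl]-8-oxononadeca-2,10,12,16,18-pentaenoic acid | CCC(=C/[C@H](C)C/C=C/C(C)=C/[C@@H](CO[Si](C)(C)C(C)(C)C)C(=O)[C@H](C)[C@H](O[Si](C)(C)C(C)(C)C)[C@H](C)C/C(C)=C/C(=O)O)/C=C/[C@H]1OC(=O)C=C[C@@H]1C | intermediate
45 | (2E,5R,6R,7R,9S,10E,12E,15R,16Z,18E)-17-ethyl-6-hydroxy-9-(hydroxymethyl)-3,5,7,11,15-pentamethyl-19-[(2R,3S)-3-methyl-6-oxo-3,6-dihydro-2H-pyran-2-yl]-8-oxononadeca-2,10,12,16,18-pentaenoic acid | CCC(=C/[C@H](C)C/C=C/C(C)=C/[C@@H](CO)C(=O)[C@H](C)[C@H](O)[C@H](C)C/C(C)=C/C(=O)O)/C=C/[C@H]1OC(=O)C=C[C@@H]1C | target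

**Totals**
Total step count: 24.
Longest linear sequence: 13 steps (steps 1–6, 10–13, 22–24, from bromo alcohol 1).

**Three steps most likely to fail**

Step 18 is the first risk. The iodo-ylide olefination of a lactol usually gives a modest yield, and the excess base can epimerise the α-center. The fallback sets out from lactone 33 and uses a protected open-chain aldehyde instead of the lactol. The lactone is opened with MeNH(OMe)·HCl and i-PrMgCl to (R)-4-hydroxy-N-methoxy-N,2-dimethylbutanamide F1. This is silylated with TBSCl and imidazole to (R)-4-(tert-butyldimethylsilyloxy)-N-methoxy-N,2-dimethylbutanamide F2 and reduced with i-Bu2AlH at −78 °C to (R)-4-(tert-butyldimethylsilyloxy)-2-methylbutanal F3. Olefination with iodo ylide 38 then gives tert-butyl{[(3R,4Z)-5-iodo-3-methylhept-4-en-1-yl]oxy}dimethylsilane F4, and CSA in MeOH removes the silyl group, which comes back to the route at 39.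

Step 19 is the second risk. In the Heck coupling the allylic lactone oxygen can be lost by β-elimination, and the hindered Z-iodide may react slowly or isomerise. The fallback sets out from vinyl lactone 32 and moves the bond formation to a cross-coupling. Cross-metathesis of 32 with vinylboronic acid pinacol ester, using the second-generation Hoveyda–Grubbs catalyst (H2IMes)Cl2Ru=CH(C6H4-2-OiPr), gives (5S,6R)-5-methyl-6-[(E)-2-(4,4,5,5-tetramethyl-1,3,2-dioxaborolan-2-yl)vinyl]-5,6-dihydro-2H-pyran-2-one F5. Suzuki–Miyaura coupling of this boronate with iodide 39 (Pd(PPh3)4, TlOEt, THF/H2O, rt) comes back to the route at 40.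

Step 22 is the third risk. The aqueous base of the Suzuki coupling may open the lactone or damage the polyene. The fallback sets out from aldehyde 41 and replaces boron by tin so that the coupling runs without base. Stannyl-olefination of 41 with Bu3SnCHBr2, CrCl2 and LiI in THF/DMF gives (5S,6R)-6-[(1E,3Z,5R,7E)-3-ethyl-5-methyl-8-(tributylstannyl)octa-1,3,7-trienyl]-5-methyl-5,6-dihydro-2H-pyran-2-one F6. Stille coupling of this stannane with iodide 27 under neutral conditions (Pd2(dba)3, AsPh3, NMP, rt) comes back to the route at 43.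

**Further compounds**
F1 | step 18 | (R)-4-hydroxy-N-methoxy-N,2-dimethylbutanamide | CON(C)C(=O)[C@H](C)CCO
F2 | step 18 | (R)-4-(tert-butyldimethylsilyloxy)-N-methoxy-N,2-dimethylbutanamide | CON(C)C(=O)[C@H](C)CCO[Si](C)(C)C(C)(C)C
F3 | step 18 | (R)-4-(tert-butyldimethylsilyloxy)-2-methylbutanal | O=C[C@H](C)CCO[Si](C)(C)C(C)(C)C
F4 | step 18 | tert-butyl{[(3R,4Z)-5-iodo-3-methylhept-4-en-1-yl]oxy}dimethylsilane | CC(C)(C)[Si](C)(C)OCC[C@@H](C)/C=C(\I)CC
F5 | step 19 | (5S,6R)-5-methyl-6-[(E)-2-(4,4,5,5-tetramethyl-1,3,2-dioxaborolan-2-yl)vinyl]-5,6-dihydro-2H-pyran-2-one | CC1(C)OB(/C=C/[C@H]2OC(=O)C=C[C@@H]2C)OC1(C)C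
F6 | step 22 | (5S,6R)-6-[(1E,3Z,5R,7E)-3-ethyl-5-methyl-8-(tributylstannyl)octa-1,3,7-trienyl]-5-methyl-5,6-dihydro-2H-pyran-2-one | CCCC[Sn](CCCC)(CCCC)/C=C/C[C@@H](C)/C=C(CC)\C=C\[C@H]1OC(=O)C=C[C@@H]1C
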